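**Plan**

- Retrosynthesis: after global O-debenzylation the two interflavan bonds are cut, first C4(upper flavan)–C8(middle unit), then C4(middle unit)–C8(terminal unit). This gives a 7,4'-dibenzyloxyflavan-4-ol and two copies of one building block, 5,7,4'-tri-O-benzyl-epiafzelechin.
- The building block is traced through its flavan-3-one to a 2-aryl-3-nitro-2H-chromene, whose ring C is cut at C3–C4 (and O1–C2) into a 2-hydroxybenzaldehyde and a β-nitrostyrene.
- Enabling feature: in each epiafzelechin unit C4 is a benzylic CH2 on ring A ortho to the ring oxygen O1, and C3 is a carbinol next to the aryl-bearing C2. At the aldehyde level C4 is the formyl carbon of a salicylaldehyde, and a nitro group at C3 (a masked C3 carbonyl) makes C3 a nucleophile once O1 has added to the nitroalkene.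
- Forward: ring C is closed by an oxa-Michael/Henry sequence, the nitro group is converted to the ketone and reduced. Half of the monomer is oxidized at C4 and joined to the other half (middle–terminal dimer). The upper flavan (chalcone, flavanone, flavan-4-ol) is then attached at C8 of the middle unit, and the benzyl ethers are removed.
- Stereochemistry: C2/C3 (2R,3R, cis) of both epiafzelechin units come from one dynamic kinetic resolution by asymmetric transfer hydrogenation of the racemic flavan-3-one. C4 of the middle unit is set by cation capture anti to the C2 and C3 substituents. C2 (S) of the upper flavan comes from a kinetic resolution by transfer hydrogenation, and its C4 from axial attack anti to the 2-aryl group.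

Key step: step 3

Remark: the target is read as (2S)-7,4'-dihydroxyflavan-(4β→8)-epiafzelechin-(4β→8)-epiafzelechin, that is upper unit 2S,4R (2,4-trans), middle unit 2R,3R,4S (2,3-cis, 3,4-trans), terminal unit 2R,3R (2,3-cis).

**Route**

Step 1
Reactants: 1 2,4,6-trihydroxybenzaldehyde
Product: 3 2,4-bis(benzyloxy)-6-hydroxybenzaldehyde, via 4-O-benzyl monoether 2 (not isolated)
Conditions: BnBr (2.05 equiv), K2CO3 (2.1 equiv), DMF, 0 °C to rt
Reagents that add atoms: benzyl bromide, BrCc1ccccc1
Why: Williamson etherification under stoichiometric control, in which the 4-OH (para to the formyl group, most acidic) and then one of the two equivalent ortho OH groups are benzylated, while the last OH stays hydrogen-bonded to the aldehyde and remains free as the future O1 of ring C.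

Step 2
Reactants: 4 4-(benzyloxy)benzaldehyde; 5 nitromethane
Product: 7 (E)-1-(benzyloxy)-4-(2-nitroethenyl)benzene, via nitro alcohol 6 (not isolated)
Conditions: CH3NO2 (excess), NH4OAc, AcOH, 100 °C
Reagents that add atoms: none
Why: Henry reaction followed by dehydration, with the conjugated (E)-nitroalkene as the thermodynamic product.

Step 3
Reactants: 3 2,4-bis(benzyloxy)-6-hydroxybenzaldehyde; 7 (E)-1-(benzyloxy)-4-(2-nitroethenyl)benzene
Product: 10 5,7-bis(benzyloxy)-2-[4-(benzyloxy)phenyl]-3-nitro-2H-chromene (racemic), via oxa-Michael adduct 8 (not isolated), via nitro-aldol adduct 9 (not isolated)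
Conditions: DABCO (0.5 equiv), 7 (1.5 equiv), MeCN, 4 Å molecular sieves, 60 °C
Reagents that add atoms: none
Why: The phenoxide of 3 adds to the aryl-bearing β-carbon of nitroalkene 7 (O1–C2), the nitronate so formed at C3 attacks the neighbouring formyl carbon in an intramolecular Henry reaction (C3–C4, the ring-closing event), and loss of water from 9 gives the conjugated nitrochromene. The closest known reaction type is the oxa-Michael/Henry/dehydration synthesis of 2-aryl-3-nitro-2H-chromenes from salicylaldehydes and β-nitrostyrenes. Ring C closes by a 6-(enolexo)-exo-trig attack of the nitronate carbon on the aldehyde, allowed by Baldwin's rules. The only stereocenter that survives is C2, which is formed racemic and deliberately left uncontrolled because it lies α to the later C3 ketone and is set in step 6; the C3 and C4 centers of 9 disappear on dehydration. The step needs regioselectivity (O1 to the aryl-bearing carbon, nitronate carbon to the aldehyde), which is fixed by the polarity of the nitroalkene and the ortho relationship of OH and CHO on ring A, and the reversible additions should be drawn forward by the irreversible dehydration. The two helpers, the nitro group at C3 and the aldehyde oxidation level at C4, are taken out in steps 4 and 5.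

Step 4
Reactants: 10 5,7-bis(benzyloxy)-2-[4-(benzyloxy)phenyl]-3-nitro-2H-chromene
Product: 11 5,7-bis(benzyloxy)-2-[4-(benzyloxy)phenyl]-3-nitrochromane (racemic cis/trans mixture)
Conditions: NaBH4, THF/MeOH, 0 °C
Reagents that add atoms: none
Why: Conjugate hydride addition to the nitroalkene places hydride on C4 (the β-carbon) and makes it the CH2 of the target; the configuration at C2/C3 is irrelevant because both centers are reset in steps 5 and 6.

Step 5
Reactants: 11 5,7-bis(benzyloxy)-2-[4-(benzyloxy)phenyl]-3-nitrochromane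
Product: 15 5,7-bis(benzyloxy)-2-[4-(benzyloxy)phenyl]chroman-3-one (racemic), via sodium nitronate 12 (not isolated), via oxime 13 (not isolated), via ketimine 14 (not isolated)
Conditions: NaOMe, MeOH/THF, 0 °C; then aq. TiCl3 (4 equiv), NH4OAc buffer (pH 5), rt, argon
Reagents that add atoms: water, O
Why: Reductive Nef reaction, in which the nitronate is reduced by trivalent titanium through the oxime to the N–H ketimine and this is hydrolyzed at pH 5 to the C3 ketone, conditions mild enough for the benzyl ethers and the benzylic C2–O1 ether.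

Step 6
Reactants: 15 5,7-bis(benzyloxy)-2-[4-(benzyloxy)phenyl]chroman-3-one (racemic)
Product: 16 (2R,3R)-5,7-bis(benzyloxy)-2-[4-(benzyloxy)phenyl]chroman-3-ol (5,7,4'-tri-O-benzyl-epiafzelechin)
Conditions: RuCl(p-cymene)(TsDPEN) (2 mol %, the enantiomer that gives the (2R,3R) alcohol), HCO2H/Et3N (1:1), DMF, 40 °C, argon
Reagents that add atoms: none
Why: Noyori–Ikariya asymmetric transfer hydrogenation with dynamic kinetic resolution, in which C2–H (α to the ketone, benzylic to ring B and α to O1) should epimerize through the enol faster than reduction, the ruthenium hydride should attack C3 on the face opposite to the C2 aryl group (2,3-cis, the sense known for bulky hydrides on flavan-3-ones) and the chiral catalyst should reduce only the 2R ketone; the ligand enantiomer is chosen by trial, and the absolute configuration of 16 would be verified by debenzylating a sample and comparing it with natural (−)-epiafzelechin.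

Step 7
Reactants: 16 (2R,3R)-5,7-bis(benzyloxy)-2-[4-(benzyloxy)phenyl]chroman-3-ol
Product: 17 (2R,3R,4S)-5,7-bis(benzyloxy)-2-[4-(benzyloxy)phenyl]-4-(2-ethoxyethoxy)chroman-3-ol
Conditions: DDQ (2 equiv), 2-ethoxyethanol (5 equiv), CH2Cl2, rt
Reagents that add atoms: 2-ethoxyethanol, CCOCCO
Why: DDQ abstracts hydride from C4, the benzylic position activated by the 5,7-dialkoxy ring A, and the cation is trapped by the alcohol anti to the 2-aryl and 3-hydroxy groups; the C4 configuration is of no consequence because C4 is ionized again in step 8.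

Step 8
Reactants: 17 (2R,3R,4S)-5,7-bis(benzyloxy)-2-[4-(benzyloxy)phenyl]-4-(2-ethoxyethoxy)chroman-3-ol; 16 (2R,3R)-5,7-bis(benzyloxy)-2-[4-(benzyloxy)phenyl]chroman-3-ol (4 equiv)
Product: 18 (2R,3R,4R)-5,7-bis(benzyloxy)-2-[4-(benzyloxy)phenyl]-4-{(2R,3R)-5,7-bis(benzyloxy)-2-[4-(benzyloxy)phenyl]-3-hydroxychroman-8-yl}chroman-3-ol (hexa-O-benzyl epiafzelechin-(4β→8)-epiafzelechin)
Conditions: TMSOTf (0.2 equiv), CH2Cl2, −78 °C; excess 16 recovered
Reagents that add atoms: none
Why: Lewis acid ionization of the C4 ether gives the benzylic cation, which is captured in a Friedel–Crafts alkylation by C8 of 16 (expected to be the most nucleophilic ring A position) on the face anti to the 2-aryl and 3-hydroxy groups, setting the 3,4-trans (4β→8) linkage, while the excess of 16 suppresses self-condensation of 17.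

Step 9
Reactants: 19 1-[4-(benzyloxy)-2-hydroxyphenyl]ethanone; 4 4-(benzyloxy)benzaldehyde
Product: 21 (E)-1-[4-(benzyloxy)-2-hydroxyphenyl]-3-[4-(benzyloxy)phenyl]prop-2-en-1-one, via aldol adduct 20 (not isolated)
Conditions: KOH, EtOH, rt
Reagents that add atoms: none
Why: Claisen–Schmidt condensation of the acetophenone enolate with the non-enolizable aldehyde, with dehydration to the conjugated (E)-chalcone.

Step 10
Reactants: 21 (E)-1-[4-(benzyloxy)-2-hydroxyphenyl]-3-[4-(benzyloxy)phenyl]prop-2-en-1-one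
Product: 22 7-(benzyloxy)-2-[4-(benzyloxy)phenyl]chroman-4-one (racemic)
Conditions: NaOAc, EtOH/H2O, reflux
Reagents that add atoms: none
Why: Intramolecular oxa-Michael addition of the phenol to the enone under equilibrating conditions gives the racemic flavanone, and uncyclized chalcone can be recycled.

Step 11
Reactants: 22 7-(benzyloxy)-2-[4-(benzyloxy)phenyl]chroman-4-one (racemic)
Product: 23 (2S,4S)-7-(benzyloxy)-2-[4-(benzyloxy)phenyl]chroman-4-ol
Conditions: RuCl(p-cymene)[(S,S)-TsDPEN] (1 mol %), HCO2H/Et3N (5:2), EtOAc, rt, stopped near half conversion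
Reagents that add atoms: none
Why: Kinetic resolution by Noyori–Ikariya transfer hydrogenation, in which the (S,S) catalyst delivers hydride to the face of the aryl ketone that gives the 4S carbinol, a trajectory that is the favored axial one only for the 2S ketone, so that (2S)-22 should be reduced to the 2,4-cis alcohol while (2R)-22 remains, is separated and can be racemized with base and recycled.

Step 12
Reactants: 23 (2S,4S)-7-(benzyloxy)-2-[4-(benzyloxy)phenyl]chroman-4-ol; 18 hexa-O-benzyl epiafzelechin-(4β→8)-epiafzelechin (2 equiv)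
Product: 24 octa-O-benzyl ether of the target [(2S,4R)-7,4'-di-O-benzylflavan-(4→8)-(2R,3R,4S)-5,7,4'-tri-O-benzylepiafzelechin-(4→8)-(2R,3R)-5,7,4'-tri-O-benzylepiafzelechin]
Conditions: BF3·OEt2 (0.3 equiv), 4 Å molecular sieves, CH2Cl2, −40 to 0 °C; excess 18 recovered
Reagents that add atoms: none
Why: Ionization of the benzylic alcohol with loss of water gives the C4 cation stabilized by O1 (ortho) and the 7-benzyloxy group (para), and Friedel–Crafts attack by C8 of the C4-linked epiafzelechin unit of 18 (the future middle unit; this carbon is flanked by O1 and O7 and expected to be the most nucleophilic free position) should occur axially, anti to the equatorial 2-aryl group, to give the 2,4-trans (4R) linkage.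

Step 13
Reactants: 24 octa-O-benzyl ether of the target
Product: 25 (2S)-7,4'-dihydroxyflavan-(4β→8)-epiafzelechin-(4β→8)-epiafzelechin (target)
Conditions: H2 (1 atm), Pd(OH)2/C, THF/MeOH/H2O, rt
Reagents that add atoms: none
Why: Hydrogenolysis of the eight benzyl ethers under neutral conditions should leave the interflavan bonds, the C2–O1 ethers and all stereocenters untouched.

**Compound list**

1 | 2,4,6-trihydroxybenzaldehyde | O=Cc1c(O)cc(O)cc1O | starting material
2 | 4-(benzyloxy)-2,6-dihydroxybenzaldehyde | O=Cc1c(O)cc(OCc2ccccc2)cc1O | intermediate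
3 | 2,4-bis(benzyloxy)-6-hydroxybenzaldehyde | O=Cc1c(O)cc(OCc2ccccc2)cc1OCc1ccccc1 | intermediate
4 | 4-(benzyloxy)benzaldehyde | O=Cc1ccc(OCc2ccccc2)cc1 | starting material
5 | nitromethane | C[N+](=O)[O-] | starting material
6 | 1-[4-(benzyloxy)phenyl]-2-nitroethanol (racemic) | OC(C[N+](=O)[O-])c1ccc(OCc2ccccc2)cc1 | intermediate
7 | (E)-1-(benzyloxy)-4-(2-nitroethenyl)benzene | [O-][N+](=O)/C=C/c1ccc(OCc2ccccc2)cc1 | intermediate
8 | 2,4-bis(benzyloxy)-6-{1-[4-(benzyloxy)phenyl]-2-nitroethoxy}benzaldehyde (racemic) | O=Cc1c(OCc2ccccc2)cc(OCc2ccccc2)cc1OC(C[N+](=O)[O-])c1ccc(OCc2ccccc2)cc1 | intermediate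
9 | 5,7-bis(benzyloxy)-2-[4-(benzyloxy)phenyl]-3-nitrochroman-4-ol (mixture of stereoisomers) | OC1c2c(OCc3ccccc3)cc(OCc3ccccc3)cc2OC(c2ccc(OCc3ccccc3)cc2)C1[N+](=O)[O-] | intermediate
10 | 5,7-bis(benzyloxy)-2-[4-(benzyloxy)phenyl]-3-nitro-2H-chromene (racemic) | [O-][N+](=O)C1=Cc2c(OCc3ccccc3)cc(OCc3ccccc3)cc2OC1c1ccc(OCc2ccccc2)cc1 | intermediate
11 | 5,7-bis(benzyloxy)-2-[4-(benzyloxy)phenyl]-3-nitrochromane (racemic cis/trans mixture) | [O-][N+](=O)C1Cc2c(OCc3ccccc3)cc(OCc3ccccc3)cc2OC1c1ccc(OCc2ccccc2)cc1 | intermediate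
12 | sodium nitronate of 11 | [Na+].[O-][N+]([O-])=C1Cc2c(OCc3ccccc3)cc(OCc3ccccc3)cc2OC1c1ccc(OCc2ccccc2)cc1 | intermediate
13 | 5,7-bis(benzyloxy)-2-[4-(benzyloxy)phenyl]chroman-3-one oxime | ON=C1Cc2c(OCc3ccccc3)cc(OCc3ccccc3)cc2OC1c1ccc(OCc2ccccc2)cc1 | intermediate
14 | 5,7-bis(benzyloxy)-2-[4-(benzyloxy)phenyl]chroman-3-imine | N=C1Cc2c(OCc3ccccc3)cc(OCc3ccccc3)cc2OC1c1ccc(OCc2ccccc2)cc1 | intermediate
15 | 5,7-bis(benzyloxy)-2-[4-(benzyloxy)phenyl]chroman-3-one (racemic) | O=C1Cc2c(OCc3ccccc3)cc(OCc3ccccc3)cc2OC1c1ccc(OCc2ccccc2)cc1 | intermediate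
16 | (2R,3R)-5,7-bis(benzyloxy)-2-[4-(benzyloxy)phenyl]chroman-3-ol | O[C@@H]1Cc2c(OCc3ccccc3)cc(OCc3ccccc3)cc2O[C@@H]1c1ccc(OCc2ccccc2)cc1 | intermediate
17 | (2R,3R,4S)-5,7-bis(benzyloxy)-2-[4-(benzyloxy)phenyl]-4-(2-ethoxyethoxy)chroman-3-ol | c1c(OCc3ccccc3)cc(OCc3ccccc3)c2c1O[C@H](c1ccc(OCc3ccccc3)cc1)[C@H](O)[C@H]2OCCOCC | intermediate
18 | (2R,3R,4R)-5,7-bis(benzyloxy)-2-[4-(benzyloxy)phenyl]-4-{(2R,3R)-5,7-bis(benzyloxy)-2-[4-(benzyloxy)phenyl]-3-hydroxychroman-8-yl}chroman-3-ol | c1c(OCc3ccccc3)cc(OCc3ccccc3)c2c1O[C@H](c1ccc(OCc3ccccc3)cc1)[C@H](O)[C@H]2c1c(OCc3ccccc3)cc(OCc3ccccc3)c2c1O[C@H](c1ccc(OCc3ccccc3)cc1)[C@H](O)C2 | intermediate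
19 | 1-[4-(benzyloxy)-2-hydroxyphenyl]ethanone | CC(=O)c1ccc(OCc2ccccc2)cc1O | starting material
20 | 1-[4-(benzyloxy)-2-hydroxyphenyl]-3-[4-(benzyloxy)phenyl]-3-hydroxypropan-1-one (racemic) | O=C(CC(O)c1ccc(OCc2ccccc2)cc1)c1ccc(OCc2ccccc2)cc1O | intermediate
21 | (E)-1-[4-(benzyloxy)-2-hydroxyphenyl]-3-[4-(benzyloxy)phenyl]prop-2-en-1-one | O=C(/C=C/c1ccc(OCc2ccccc2)cc1)c1ccc(OCc2ccccc2)cc1O | intermediate
22 | 7-(benzyloxy)-2-[4-(benzyloxy)phenyl]chroman-4-one (racemic) | O=C1CC(c2ccc(OCc3ccccc3)cc2)Oc2cc(OCc3ccccc3)ccc12 | intermediate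
23 | (2S,4S)-7-(benzyloxy)-2-[4-(benzyloxy)phenyl]chroman-4-ol | C(c1ccccc1)Oc1ccc([C@@H]2C[C@H](O)c3ccc(OCc4ccccc4)cc3O2)cc1 | intermediate
24 | octa-O-benzyl ether of the target [(2S,4R)-7,4'-di-O-benzylflavan-(4→8)-(2R,3R,4S)-5,7,4'-tri-O-benzylepiafzelechin-(4→8)-(2R,3R)-5,7,4'-tri-O-benzylepiafzelechin] | C(c5ccccc5)Oc1ccc([C@@H]2C[C@@H](c3c(OCc5ccccc5)cc(OCc5ccccc5)c4c3O[C@H](c3ccc(OCc5ccccc5)cc3)[C@H](O)[C@H]4c3c(OCc5ccccc5)cc(OCc5ccccc5)c4c3O[C@H](c3ccc(OCc5ccccc5)cc3)[C@H](O)C4)c3ccc(OCc5ccccc5)cc3O2)cc1 | intermediate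
25 | (2S)-7,4'-dihydroxyflavan-(4β→8)-epiafzelechin-(4β→8)-epiafzelechin | Oc1ccc([C@@H]2C[C@@H](c3c(O)cc(O)c4c3O[C@H](c3ccc(O)cc3)[C@H](O)[C@H]4c3c(O)cc(O)c4c3O[C@H](c3ccc(O)cc3)[C@H](O)C4)c3ccc(O)cc3O2)cc1 | target

**Step count and risks**

Total step count: 13. Longest linear sequence: 9 steps (steps 1, 3, 4, 5, 6, 7, 8, 12, 13).

Steps most likely to fail:

Step 6. Epimerization at C2 may be too slow relative to reduction, or hydride may be delivered with weak asymmetric induction or the wrong relative sense, so that the alcohol forms with low enantiomeric or diastereomeric purity. The fallback sets out from 15 and replaces the catalytic resolution by diastereoselective reduction and classical resolution. Reduction with LiBH(s-Bu)3 in THF at −78 °C should give the racemic 2,3-cis alcohol, (±)-cis-5,7-bis(benzyloxy)-2-[4-(benzyloxy)phenyl]chroman-3-ol F1. Esterification with (S)-2-methoxy-2-phenylacetic acid (DCC, DMAP, CH2Cl2) gives two diastereomeric esters, the (2R,3R)-chroman-3-yl (S)-2-methoxy-2-phenylacetate F2 and the (2S,3S)-chroman-3-yl (S)-2-methoxy-2-phenylacetate F3. They are separated by chromatography or crystallization, and hydrolysis of F2 with LiOH in THF/H2O returns to the route at 16.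

Step 12. The flavan-4-yl cation may attack C6 of either unit of the dimer, the 2,4-trans selectivity may erode with the bulky nucleophile, and the cation may self-condense through its flavene. The fallback sets out from 23 and 16 and reverses the order of assembly so that the sensitive coupling is run on the monomer. BF3·OEt2-mediated coupling of 23 with a large excess of 16 should give the upper dimer, (2R,3R)-5,7-bis(benzyloxy)-2-[4-(benzyloxy)phenyl]-8-{(2S,4R)-7-(benzyloxy)-2-[4-(benzyloxy)phenyl]chroman-4-yl}chroman-3-ol F4. DDQ oxidation in the presence of 2-ethoxyethanol then activates C4 of the epiafzelechin unit to give the 4-(2-ethoxyethoxy) derivative of the upper dimer F5. TMSOTf-catalyzed coupling of F5 with 16 at −78 °C returns to the route at 24.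

Step 3. The oxa-Michael addition may revert and the Henry closure may be slow on the hindered, electron-rich aldehyde, leaving the nitroalkene to polymerize under the amine base. The fallback sets out from 4 and reaches the flavan-3-one without the nitro group, closing ring C at O1–C2 instead. Claisen–Schmidt condensation of 4 with commercial 1-[2,4-bis(benzyloxy)-6-hydroxyphenyl]ethanone (KOH, EtOH) gives the chalcone (E)-1-[2,4-bis(benzyloxy)-6-hydroxyphenyl]-3-[4-(benzyloxy)phenyl]prop-2-en-1-one F6. Reduction with NaBH4 in THF/EtOH at reflux, with cyclodehydration in the same flask, should give 5,7-bis(benzyloxy)-2-[4-(benzyloxy)phenyl]-2H-chromene F7. Hydroboration–oxidation (BH3·THF, then NaOH/H2O2) gives the racemic 2,3-trans alcohol, (±)-trans-5,7-bis(benzyloxy)-2-[4-(benzyloxy)phenyl]chroman-3-ol F8. Dess–Martin oxidation returns to the route at 15.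

Further compounds
F1 | step 6 | (±)-cis-5,7-bis(benzyloxy)-2-[4-(benzyloxy)phenyl]chroman-3-ol (both enantiomers) | O[C@@H]1Cc2c(OCc3ccccc3)cc(OCc3ccccc3)cc2O[C@@H]1c1ccc(OCc2ccccc2)cc1.O[C@H]1Cc2c(OCc3ccccc3)cc(OCc3ccccc3)cc2O[C@H]1c1ccc(OCc2ccccc2)cc1
F2 | step 6 | (2R,3R)-5,7-bis(benzyloxy)-2-[4-(benzyloxy)phenyl]chroman-3-yl (S)-2-methoxy-2-phenylacetate | CO[C@H](C(=O)O[C@@H]1Cc2c(OCc3ccccc3)cc(OCc3ccccc3)cc2O[C@@H]1c1ccc(OCc2ccccc2)cc1)c1ccccc1
F3 | step 6 | (2S,3S)-5,7-bis(benzyloxy)-2-[4-(benzyloxy)phenyl]chroman-3-yl (S)-2-methoxy-2-phenylacetate | CO[C@H](C(=O)O[C@H]1Cc2c(OCc3ccccc3)cc(OCc3ccccc3)cc2O[C@H]1c1ccc(OCc2ccccc2)cc1)c1ccccc1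
F4 | step 12 | (2R,3R)-5,7-bis(benzyloxy)-2-[4-(benzyloxy)phenyl]-8-{(2S,4R)-7-(benzyloxy)-2-[4-(benzyloxy)phenyl]chroman-4-yl}chroman-3-ol | C(c5ccccc5)Oc1ccc([C@@H]2C[C@@H](c3c(OCc5ccccc5)cc(OCc5ccccc5)c4c3O[C@H](c3ccc(OCc5ccccc5)cc3)[C@H](O)C4)c3ccc(OCc5ccccc5)cc3O2)cc1
F5 | step 12 | (2R,3R,4S)-5,7-bis(benzyloxy)-2-[4-(benzyloxy)phenyl]-8-{(2S,4R)-7-(benzyloxy)-2-[4-(benzyloxy)phenyl]chroman-4-yl}-4-(2-ethoxyethoxy)chroman-3-ol | C(c5ccccc5)Oc1ccc([C@@H]2C[C@@H](c3c(OCc5ccccc5)cc(OCc5ccccc5)c4c3O[C@H](c3ccc(OCc5ccccc5)cc3)[C@H](O)[C@H]4OCCOCC)c3ccc(OCc5ccccc5)cc3O2)cc1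
F6 | step 3 | (E)-1-[2,4-bis(benzyloxy)-6-hydroxyphenyl]-3-[4-(benzyloxy)phenyl]prop-2-en-1-one | O=C(/C=C/c1ccc(OCc2ccccc2)cc1)c1c(O)cc(OCc2ccccc2)cc1OCc1ccccc1
F7 | step 3 | 5,7-bis(benzyloxy)-2-[4-(benzyloxy)phenyl]-2H-chromene (racemic) | C1(c2ccc(OCc3ccccc3)cc2)C=Cc2c(OCc3ccccc3)cc(OCc3ccccc3)cc2O1
F8 | step 3 | (±)-trans-5,7-bis(benzyloxy)-2-[4-(benzyloxy)phenyl]chroman-3-ol (both enantiomers) | O[C@H]1Cc2c(OCc3ccccc3)cc(OCc3ccccc3)cc2O[C@@H]1c1ccc(OCc2ccccc2)cc1.O[C@@H]1Cc2c(OCc3ccccc3)cc(OCc3ccccc3)cc2O[C@H]1c1ccc(OCc2ccccc2)cc1
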